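The numbers in the tables are calculated on assumed constants; the scatter is artificial.

Count turnovers first.

all flasks: temperature 37 °C

|  | starting material | second substrate | free enzyme | remark | time |
|---|---|---|---|---|---|
| larch | 0.050 M | 3 equiv | 0.0075 mol% (in portions, 4) | run made earlier; portions every 80 min |  |
| noon | 0.015 M | 2.00 equiv | 0.015 mol% | everything together at the start | 5.0 h |
| midnight | 0.050 M | 2.00 equiv | 0.0075 mol% (in portions, 4) | the portions of free enzyme follow each other after 80 min, the first at the start | 5.0 h |

larch run (percent of the starting material charged)

| time / min | target / % |
|---|---|
| 15.0 | 2.7 |
| 30.0 | 5.0 |
| 50.0 | 7.6 |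
| 60.0 | 9.9 |
| 80.0 | 12.3 |
| 90.0 | 15.4 |
| 120 | 24.2 |

(each reading ± 0.5 percentage points)

- where the amount of starting material changes, what is given in equivalents or mol% on it follows
- no earlier run changes the charge of free enzyme; that part of a forecast is a guess

* the flask that ends with the higher amount of target, in percent of the starting material charged, or "neither" when 2 percentage points or less lies between them (noon / midnight / neither)
* final target, as a percentage of the starting material charged, in noon
* final target, as a percentage of the starting material charged, in midnight

- The main step comes first. In the larch run the first portion, 0.00187% of the starting material, gives 12.3% target in 80.0 min, so I read a turnover rate (turnover frequency), the target made per minute per enzyme, of 82.0 /min.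
- Multiplying that rate by the catalyst fraction and the working time gives a budget, as a fraction of the charge. Noon, with its catalyst present from the start, has 369%. Midnight's portions work 720 min between them, which gives 111%, so noon's budget is larger.
- Next I add the fall of starting material. In the larch run's second stretch, each portion makes 96.7% of what it made in the first, a reading that carries the scatter. The rate barely slackens, which points to zero order in starting material.
- Then I go round again with the opposite assumption. If the rate followed the concentration of starting material, dilution would cut noon's budget to 111%, level with midnight's, and each flask would end at 67.0%.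
- The rest, second substrate and any loss of enzyme, gets no number, since the larch run varies neither.
- My reckoning is that noon finishes and midnight ends somewhat short, between that figure and the full charge, so I choose noon.
- The forecast differs: it chooses midnight, with 48% in noon and 65% in midnight, and says “The data cannot separate these, so noon is very uncertain.”
- Noon gives >99.9% and midnight 93.7%, so noon ends higher. At 5.00 h midnight still holds 6.26% starting material, against 0% in noon. Midnight has thus turned 84.4% of its budget into target.

    free enzyme → unfolded enzyme (k = 3.00 × 10⁻⁵ /min, Ea = 222 kJ/mol)
    starting material + free enzyme ⇌ complex A (K = 760 /M, k = 1.60 × 10⁵ /M/min, Ea = 43.0 kJ/mol, ΔH = −40.0 kJ/mol)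
    complex A → free enzyme + target (k = 92.0 /min, Ea = 84.0 kJ/mol)
    second substrate + free enzyme ⇌ complex B (K = 19.0 /M, k = 1.00 × 10⁵ /M/min, Ea = 38.0 kJ/mol, ΔH = 12.0 kJ/mol)
    complex B → free enzyme + second product (k = 22.0 /min, Ea = 79.0 kJ/mol)
    free enzyme + target → spent catalyst (k = 0.0220 /M/min, Ea = 59.0 kJ/mol)
    (constants at 37 °C)

- Take noon read at 80 min: the turnover rate gives a budget of 98.4% there. The computed flask holds less, 79.3% target, with 51.2% of the catalyst standing as complex A.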